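Everything rests on making ring A, the cyclopentane, by contraction of a cyclohexane. In ring A the carbinol CH(OH) bonded to the spiro carbon and the neighbouring CH that carries the C(=CH2) carbon of the triene are cis; with that alkene carbon read as an acyl carbon this is a cis-2-oxycyclopentyl methyl ketone. One stereospecific 1,2-shift delivers it: the precursor is a spiro[5.5]undecane whose extra ring holds a tertiary methyl carbinol silyl ether next to a trans-disposed epoxide, and acid opening of the epoxide at the carbon beside the carbinol lets the ring CH2 migrate, forming the ring A bond, the ketone and the new stereocentre at once.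

Key step: step 6

Remarks
- Labels: ring A = cyclopentane of the target; ring B = its cyclohexane; ring C = the six-membered forerunner of ring A. C-s = spiro carbon; C-p = ring B CH with the oxypropyl chain; C-k = ring B carbon that is ketal, then ketone, then alkylidene; C-q = ring B methyl carbinol carbon; C-d = CH–O carbon bonded to C-s; C-e = its neighbour (migration terminus); C-a = methyl carbinol carbon of ring C that becomes the acetyl carbon; C-b, C-c = the two CH2 groups (C-b bonded to C-a in ring C and to C-e in ring A).
- Assumption: the five starting materials of the compound list are purchased.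
- Assumption: the hydroxyl of the later acetoxymethyl branch is carried free through the cross-coupling and acetylated afterwards, since an allylic acetate on a dienylboronate is open to ionisation by zerovalent palladium.
- Assumption: both triethylsilyl ethers survive the mild ketal hydrolysis of step 8; loss of the C-q silyl group there would be harmless.

Step 1
Reactants: 1 (3-bromopropoxy)(tert-butyl)dimethylsilane; 2 1,4-dioxaspiro[4.5]dec-6-en-8-one
Product: 5 (6S)-6-{3-[(tert-butyldimethylsilyl)oxy]propyl}-7-(hydroxymethylidene)-1,4-dioxaspiro[4.5]decan-8-one (enol form of the 7-carbaldehyde), via Grignard reagent 3 (not isolated), via magnesium enolate 4 (not isolated)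
Conditions: 1, Mg, Et2O, rt; CuCl (5 mol %), 1-[α-(dimethylamino)-2-(diphenylphosphino)benzyl]-2-(diphenylphosphino)ferrocene (Taniaphos, 6 mol %, enantiomer chosen to give 6S), 2, tBuOMe, −78 °C; then CF3CH2OCHO, THF, −78 → 0 °C; aq. NH4Cl
Reagents that add atoms: 2,2,2-trifluoroethyl formate, O=COCC(F)(F)F
Why: Copper-catalysed enantioselective conjugate addition of the Grignard reagent, in which the chiral ferrocenyl diphosphine selects the enone face and so sets C-p as S, leaves a regiodefined magnesium enolate that undergoes Claisen-type C-formylation with the activated formate only at the carbon between the carbonyl group and C-p.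

Step 2
Reactants: 5 (6S)-6-{3-[(tert-butyldimethylsilyl)oxy]propyl}-7-(hydroxymethylidene)-1,4-dioxaspiro[4.5]decan-8-one; 6 but-3-en-2-one (methyl vinyl ketone)
Product: 8 spiro enedione (ring C cyclohex-2-en-1-one with C-a carbonyl and C-d=C-e alkene, spiro-linked at C-s to the ring B cyclohexanone that keeps the ethylene ketal at C-k and the silyloxypropyl chain at C-p; C-d cis to that chain), via Michael adduct 7 (not isolated)
Conditions: 6 (1.5 equiv), Et3N (0.3 equiv), THF, 0 °C → rt; then pyrrolidine (0.3 equiv), AcOH (0.3 equiv), PhMe, 60 °C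
Reagents that add atoms: none
Why: Amine-mediated Michael addition of the enolised formyl ketone to methyl vinyl ketone builds the quaternary spiro carbon C-s with the oxobutyl arm entering anti to the neighbouring C-p side chain, and the amine-catalysed intramolecular aldol condensation of the methyl ketone onto the non-enolisable aldehyde (6-enolexo-exo-trig, then dehydration) closes ring C as a Robinson-type spiroannulation.

Step 3
Reactants: 8 spiro enedione
Product: 9 diol (both carbonyl groups converted into methyl carbinols; C-a hydroxyl syn to C-q across ring C; C-q hydroxyl cis to the C-p chain)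
Conditions: MeLi (4 equiv), CeCl3 (4 equiv), THF, −78 °C; aq. NH4Cl
Reagents that add atoms: methyllithium, [Li]C
Why: Organocerium 1,2-addition (no enolisation, no conjugate addition) occurs first at the unhindered enone carbonyl, where axial attack on the half-chair of ring C with the still trigonal C-q branch pseudoaxial should place the new hydroxyl on C-a syn to C-q, and then at the neopentyl ring B ketone from the face anti to the C-p side chain so that the C-q hydroxyl ends cis to that chain, minor epimers being removed by chromatography at this stage.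

Step 4
Reactants: 9 diol
Product: 10 bis(triethylsilyl) ether of 9
Conditions: Et3SiOTf (3 equiv), 2,6-lutidine (5 equiv), CH2Cl2, −78 → 0 °C
Reagents that add atoms: triethylsilyl trifluoromethanesulfonate, CC[Si](CC)(CC)OS(=O)(=O)C(F)(F)F
Why: Silyl triflate silylation of both hindered tertiary alcohols under lutidine buffering masks the hydroxyls, so that neither can direct the peracid or add to the epoxide later, and puts on C-a the silyloxy donor that the key step requires.

Step 5
Reactants: 10 bis(triethylsilyl) ether
Product: 11 trans-epoxy silyl ether (epoxide on C-d and C-e on the ring C face anti to the C-a silyloxy group and syn to C-p)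
Conditions: mCPBA (1.5 equiv), NaHCO3, CH2Cl2, 0 °C
Reagents that add atoms: 3-chloroperoxybenzoic acid, OOC(=O)c1cccc(Cl)c1
Why: Prilezhaev epoxidation of the only alkene should take place on the face anti to the allylic silyloxy group on C-a and to the fully substituted C-q branch of the spiro carbon, that is syn to the small C-a methyl group, which gives the trans epoxy silyl ether and fixes the later carbinol configuration at C-d.

Step 6
Reactants: 11 trans-epoxy silyl ether
Product: 12 cis-2-(triethylsilyloxy)cyclopentyl methyl ketone spiro core (acetyl on C-e and Et3SiO on C-d cis, both syn to C-p; ring B unchanged)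
Conditions: Et3SiOTf (0.3 equiv), 2,6-di-tert-butyl-4-methylpyridine (0.5 equiv), CH2Cl2, −78 → −40 °C
Reagents that add atoms: none
Why: Et3SiOTf silylates the epoxide oxygen, the C-e–O bond (the epoxide carbon next to the silyloxy carbon C-a) lengthens, and the ring bond C-a–C-b that lies antiperiplanar to it shifts to C-e with inversion while C-a becomes a silyloxocarbenium ion that hands its Et3Si group to the next epoxide, so the promoter turns over and the product leaves as the β-silyloxy ketone. The closest known reaction type is the Lewis-acid semipinacol rearrangement of 2,3-epoxy alcohol silyl ethers in its silyl-triflate form, which includes the contraction of epoxycyclohexanols to 2-oxycyclopentyl ketones. Ring A is closed by this suprafacial 1,2-alkyl shift (contraction of ring C from six to five members through the new C-b–C-e bond) and not by a polar cyclisation. The one new stereocentre, C-e, is fixed by the inversion at the migration terminus, and because the epoxide oxygen stays on C-d with retention the acetyl group and the C-d oxygen end cis. The step needs cleavage of C-e–O instead of C-d–O, secured by the push of the silyloxy group and by the neopentyl position of C-d beside the spiro carbon, and ring-bond instead of methyl migration, secured by the trans relation of silyloxy group and epoxide, which puts the methyl group syn to the leaving oxygen. At −78 °C and with the hindered pyridine base the ketal and the other silyl ethers are expected to be spectators.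

Step 7
Reactants: 12 methyl ketone
Product: 14 enol triflate (CH2=C(OTf) on C-e; otherwise as 12), via potassium enolate 13 (not isolated)
Conditions: KN(SiMe3)2 (1.2 equiv), THF, −78 °C; then PhNTf2 (1.3 equiv), −78 → 0 °C
Reagents that add atoms: N-phenylbis(trifluoromethanesulfonimide), O=S(=O)(N(c1ccccc1)S(=O)(=O)C(F)(F)F)C(F)(F)F
Why: Kinetic deprotonation of the methyl ketone at the unhindered methyl group by the bulky amide base and O-triflation of the enolate (enol triflate formation) park the ketone as the 1,1-disubstituted alkenyl triflate needed for the cross-coupling and remove the only other carbonyl group before ring B is elaborated, without touching a stereocentre.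

Step 8
Reactants: 14 enol triflate
Product: 15 ring B ketone (14 with the ketal at C-k hydrolysed)
Conditions: PPTS (0.2 equiv), acetone/H2O (10:1), 40 °C
Reagents that add atoms: water, O
Why: Mild acid-catalysed hydrolysis (transketalisation) of the dioxolane in wet acetone frees the C-k ketone while the alkenyl triflate, the primary tert-butyldimethylsilyl ether and the hindered triethylsilyl ethers persist.

Step 9
Reactants: 15 ring B ketone
Product: 16 tertiary allylic alcohol (C-k carries OH and prop-1-en-2-yl; epimers at C-k, unassigned)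
Conditions: CH2=C(CH3)MgBr (3 equiv), CeCl3 (3 equiv), THF, −78 °C; aq. NH4Cl
Reagents that add atoms: prop-1-en-2-ylmagnesium bromide, C=C(C)[Mg]Br
Why: Organocerium 1,2-addition delivers the propenyl group to the hindered, enolisable ketone while the alkenyl triflate is inert at −78 °C, and the configuration of the new carbinol carbon is irrelevant because the next step erases it.

Step 10
Reactants: 16 tertiary allylic alcohol
Product: 17 Z enal (C-k=C(CH3)CHO with the formyl group cis to C-p; otherwise as 14)
Conditions: pyridinium chlorochromate [C5H5NH][CrO3Cl] (3 equiv), NaOAc, 4 Å molecular sieves, CH2Cl2, rt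
Reagents that add atoms: pyridinium chlorochromate, [O-][Cr](=O)(=O)Cl.c1cc[nH+]cc1
Why: Babler–Dauben oxidative transposition, in which the chromate ester of the tertiary allylic alcohol undergoes a [3,3]-sigmatropic shift and the primary allylic chromate is oxidised to the enal, should favour the transition state that keeps the propenyl methyl group away from the substituted C-p and so place the formyl group cis to C-p, any E isomer being removable by chromatography.

Step 11
Reactants: 18 tert-butyldimethyl(prop-2-yn-1-yloxy)silane
Product: 20 methyl 4-[(tert-butyldimethylsilyl)oxy]but-2-ynoate, via lithium acetylide 19 (not isolated)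
Conditions: n-BuLi (1.05 equiv), THF, −78 °C; then ClCO2Me, −78 → 0 °C
Reagents that add atoms: methyl chloroformate, COC(=O)Cl
Why: Deprotonation of the terminal alkyne and C-acylation of the lithium acetylide with the chloroformate give the ynoate.

Step 12
Reactants: 20 methyl 4-[(tert-butyldimethylsilyl)oxy]but-2-ynoate; 21 5-bromo-2-methylpent-2-ene
Product: 25 methyl (2Z)-3-({[tert-butyl(dimethyl)silyl]oxy}methyl)-7-methylocta-2,6-dienoate, via Grignard reagent 22 (not isolated), via organocopper reagent 23 (not isolated), via alkenylcopper adduct 24 (not isolated)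
Conditions: 21, Mg, THF, rt; CuBr·SMe2 (1.0 equiv), THF, −40 °C; 20, −78 °C; MeOH then aq. NH4Cl at −78 °C
Reagents that add atoms: none
Why: Stoichiometric organocopper syn-carbometallation (conjugate addition) of the ynoate at −78 °C and cold protonation with retention place the new alkyl group and the vinylic hydrogen cis, so that the ester is cis to the silyloxymethyl group and the Z geometry of the later acetoxymethyl alkene is fixed.

Step 13
Reactants: 25 Z enoate
Product: 26 (2Z)-3-({[tert-butyl(dimethyl)silyl]oxy}methyl)-7-methylocta-2,6-dien-1-ol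
Conditions: iBu2AlH (2.2 equiv), CH2Cl2, −78 °C; aq. potassium sodium tartrate
Reagents that add atoms: none
Why: 1,2-Reduction of the conjugated ester by the aluminium hydride at low temperature gives the allylic alcohol without touching the alkene geometry or the silyl ether.

Step 14
Reactants: 26 Z allylic alcohol
Product: 27 (2Z)-3-({[tert-butyl(dimethyl)silyl]oxy}methyl)-7-methylocta-2,6-dienal
Conditions: MnO2 (15 equiv), CH2Cl2, rt
Reagents that add atoms: none
Why: Chemoselective MnO2 oxidation of the primary allylic alcohol gives the enal under neutral conditions that should not isomerise the Z alkene.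

Step 15
Reactants: 27 Z enal
Product: 28 tert-butyldimethyl{[(2Z,4E)-2-(4-methylpent-3-en-1-yl)-5-(4,4,5,5-tetramethyl-1,3,2-dioxaborolan-2-yl)penta-2,4-dien-1-yl]oxy}silane
Conditions: CrCl2 (8 equiv), Cl2CHB(pin) (2 equiv), LiI (4 equiv), THF, rt
Reagents that add atoms: 2-(dichloromethyl)-4,4,5,5-tetramethyl-1,3,2-dioxaborolane, ClC(Cl)B1OC(C)(C)C(C)(C)O1
Why: Takai–Utimoto borylative olefination, in which the geminal dichromium species formed from the dihalomethylboronate adds to the aldehyde and eliminates anti-selectively, gives the E alkenylboronate and leaves the existing Z alkene intact.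

Step 16
Reactants: 28 silylated dienylboronate
Product: 29 (2Z,4E)-2-(4-methylpent-3-en-1-yl)-5-(4,4,5,5-tetramethyl-1,3,2-dioxaborolan-2-yl)penta-2,4-dien-1-ol
Conditions: camphorsulfonic acid (10 mol %), MeOH/CH2Cl2, 0 °C
Reagents that add atoms: none
Why: Acid-catalysed methanolysis of the primary silyl ether, to which the pinacol boronate is stable, frees the hydroxyl so that it will be the only unprotected alcohol after the coupling.

Step 17
Reactants: 17 Z enal enol triflate; 29 dienylboronate alcohol
Product: 30 triene alcohol (CH2=C(C-e)–CH=CH–CH=C(CH2OH)(CH2CH2CH=CMe2) with E then Z geometry; ring A, ring B and silyl ethers as in 17)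
Conditions: Pd(PPh3)4 (5 mol %), K3PO4 (3 equiv), THF/H2O, 45 °C
Reagents that add atoms: none
Why: Suzuki–Miyaura coupling, in which zerovalent palladium inserts into the alkenyl C–OTf bond and base-assisted transmetallation from the dienylboronate and reductive elimination join the two sp2 carbons with retention of both alkene geometries, gives the 2-substituted triene while the enal, the free allylic alcohol and the silyl ethers are tolerated.

Step 18
Reactants: 30 triene alcohol
Product: 31 triene acetate (acetate of 30)
Conditions: Ac2O (1.5 equiv), pyridine, DMAP (5 mol %), CH2Cl2, 0 °C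
Reagents that add atoms: acetic anhydride, CC(=O)OC(C)=O
Why: Acylation of the single free, primary allylic hydroxyl installs the acetate without any demand on selectivity, since every other oxygen is silylated.

Step 19
Reactants: 31 triene acetate
Product: 32 target CNP0205332.1
Conditions: HF·pyridine, pyridine, THF, 0 °C → rt
Reagents that add atoms: none
Why: Fluoride-mediated cleavage of the three silyl ethers under buffered, weakly acidic conditions that spare the allylic acetate, the enal and the triene should deliver the target with all stereocentres and alkene geometries unchanged.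

Compound list
1 | (3-bromopropoxy)(tert-butyl)dimethylsilane | BrCCCO[Si](C)(C)C(C)(C)C | starting material
2 | 1,4-dioxaspiro[4.5]dec-6-en-8-one | O=C1CCC2(OCCO2)C=C1 | starting material
3 | {3-[(tert-butyldimethylsilyl)oxy]propyl}magnesium bromide | Br[Mg]CCCO[Si](C)(C)C(C)(C)C | intermediate
4 | bromomagnesium (6S)-6-{3-[(tert-butyldimethylsilyl)oxy]propyl}-1,4-dioxaspiro[4.5]dec-7-en-8-olate | Br[Mg]OC1=C[C@H](CCCO[Si](C)(C)C(C)(C)C)C2(OCCO2)CC1 | intermediate
5 | (6S)-6-{3-[(tert-butyldimethylsilyl)oxy]propyl}-7-(hydroxymethylidene)-1,4-dioxaspiro[4.5]decan-8-one | O=C1CCC2(OCCO2)[C@@H](CCCO[Si](C)(C)C(C)(C)C)C1=CO | intermediate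
6 | but-3-en-2-one (methyl vinyl ketone) | CC(=O)C=C | starting material
7 | (6S,7S)-6-{3-[(tert-butyldimethylsilyl)oxy]propyl}-8-oxo-7-(3-oxobutyl)-1,4-dioxaspiro[4.5]decane-7-carbaldehyde | CC(=O)CC[C@]1([C@H](CCCO[Si](C)(C)C(C)(C)C)C2(OCCO2)CCC1=O)C=O | intermediate
8 | spiro enedione (ring C enone, ring B ketone, ketal at C-k, C-d cis to the C-p chain) | O=C1CC[C@]2([C@H](CCCO[Si](C)(C)C(C)(C)C)C3(OCCO3)CCC2=O)C=C1 | intermediate
9 | diol (C-a hydroxyl syn to C-q; C-q hydroxyl cis to the C-p chain) | C[C@]1(O)CC[C@]2([C@H](CCCO[Si](C)(C)C(C)(C)C)C3(OCCO3)CC[C@]2(C)O)C=C1 | intermediate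
10 | bis(triethylsilyl) ether of 9 | C[C@]1(O[Si](CC)(CC)CC)CC[C@]2([C@H](CCCO[Si](C)(C)C(C)(C)C)C3(OCCO3)CC[C@]2(C)O[Si](CC)(CC)CC)C=C1 | intermediate
11 | trans-epoxy silyl ether (epoxide anti to the C-a silyloxy group, syn to C-p) | C[C@]1(O[Si](CC)(CC)CC)CC[C@]2([C@H](CCCO[Si](C)(C)C(C)(C)C)C3(OCCO3)CC[C@]2(C)O[Si](CC)(CC)CC)[C@@H]4O[C@H]14 | intermediate
12 | cis-2-(triethylsilyloxy)cyclopentyl methyl ketone spiro core | CC(=O)[C@@H]1CC[C@]2([C@H](CCCO[Si](C)(C)C(C)(C)C)C3(OCCO3)CC[C@]2(C)O[Si](CC)(CC)CC)[C@@H]1O[Si](CC)(CC)CC | intermediate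
13 | potassium enolate of 12 (methyl side) | C=C(O[K])[C@@H]1CC[C@]2([C@H](CCCO[Si](C)(C)C(C)(C)C)C3(OCCO3)CC[C@]2(C)O[Si](CC)(CC)CC)[C@@H]1O[Si](CC)(CC)CC | intermediate
14 | enol triflate of 12 | C=C(OS(=O)(=O)C(F)(F)F)[C@@H]1CC[C@]2([C@H](CCCO[Si](C)(C)C(C)(C)C)C3(OCCO3)CC[C@]2(C)O[Si](CC)(CC)CC)[C@@H]1O[Si](CC)(CC)CC | intermediate
15 | ring B ketone (C-k carbonyl) | C=C(OS(=O)(=O)C(F)(F)F)[C@@H]1CC[C@]2([C@H](CCCO[Si](C)(C)C(C)(C)C)C(=O)CC[C@]2(C)O[Si](CC)(CC)CC)[C@@H]1O[Si](CC)(CC)CC | intermediate
16 | tertiary allylic alcohol (C-k with OH and prop-1-en-2-yl, C-k epimers) | C=C(OS(=O)(=O)C(F)(F)F)[C@@H]1CC[C@]2([C@H](CCCO[Si](C)(C)C(C)(C)C)C(O)(C(C)=C)CC[C@]2(C)O[Si](CC)(CC)CC)[C@@H]1O[Si](CC)(CC)CC | intermediate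
17 | Z enal enol triflate (formyl cis to C-p) | C=C(OS(=O)(=O)C(F)(F)F)[C@@H]1CC[C@]2([C@H](CCCO[Si](C)(C)C(C)(C)C)/C(=C(/C)C=O)CC[C@]2(C)O[Si](CC)(CC)CC)[C@@H]1O[Si](CC)(CC)CC | intermediate
18 | tert-butyldimethyl(prop-2-yn-1-yloxy)silane | C#CCO[Si](C)(C)C(C)(C)C | starting material
19 | {3-[(tert-butyldimethylsilyl)oxy]prop-1-yn-1-yl}lithium | [Li]C#CCO[Si](C)(C)C(C)(C)C | intermediate
20 | methyl 4-[(tert-butyldimethylsilyl)oxy]but-2-ynoate | COC(=O)C#CCO[Si](C)(C)C(C)(C)C | intermediate
21 | 5-bromo-2-methylpent-2-ene | CC(C)=CCCBr | starting material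
22 | (4-methylpent-3-en-1-yl)magnesium bromide | CC(C)=CCC[Mg]Br | intermediate
23 | (4-methylpent-3-en-1-yl)copper (MgBr2 complex) | CC(C)=CCC[Cu] | intermediate
24 | alkenylcopper adduct (copper on C2, cis to the 4-methylpent-3-enyl group) | COC(=O)/C([Cu])=C(/CCC=C(C)C)CO[Si](C)(C)C(C)(C)C | intermediate
25 | methyl (2Z)-3-({[tert-butyl(dimethyl)silyl]oxy}methyl)-7-methylocta-2,6-dienoate | COC(=O)/C=C(/CCC=C(C)C)CO[Si](C)(C)C(C)(C)C | intermediate
26 | (2Z)-3-({[tert-butyl(dimethyl)silyl]oxy}methyl)-7-methylocta-2,6-dien-1-ol | OC/C=C(/CCC=C(C)C)CO[Si](C)(C)C(C)(C)C | intermediate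
27 | (2Z)-3-({[tert-butyl(dimethyl)silyl]oxy}methyl)-7-methylocta-2,6-dienal | O=C/C=C(/CCC=C(C)C)CO[Si](C)(C)C(C)(C)C | intermediate
28 | tert-butyldimethyl{[(2Z,4E)-2-(4-methylpent-3-en-1-yl)-5-(4,4,5,5-tetramethyl-1,3,2-dioxaborolan-2-yl)penta-2,4-dien-1-yl]oxy}silane | CC1(C)OB(/C=C/C=C(/CCC=C(C)C)CO[Si](C)(C)C(C)(C)C)OC1(C)C | intermediate
29 | (2Z,4E)-2-(4-methylpent-3-en-1-yl)-5-(4,4,5,5-tetramethyl-1,3,2-dioxaborolan-2-yl)penta-2,4-dien-1-ol | CC1(C)OB(/C=C/C=C(/CCC=C(C)C)CO)OC1(C)C | intermediate
30 | triene alcohol (coupling product, three silyl ethers retained) | C=C(/C=C/C=C(/CCC=C(C)C)CO)[C@@H]1CC[C@]2([C@H](CCCO[Si](C)(C)C(C)(C)C)/C(=C(/C)C=O)CC[C@]2(C)O[Si](CC)(CC)CC)[C@@H]1O[Si](CC)(CC)CC | intermediate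
31 | triene acetate (acetate of 30) | C=C(/C=C/C=C(/CCC=C(C)C)COC(C)=O)[C@@H]1CC[C@]2([C@H](CCCO[Si](C)(C)C(C)(C)C)/C(=C(/C)C=O)CC[C@]2(C)O[Si](CC)(CC)CC)[C@@H]1O[Si](CC)(CC)CC | intermediate
32 | CNP0205332.1 | C=C(/C=C/C=C(/CCC=C(C)C)COC(C)=O)[C@@H]1CC[C@]2([C@H](CCCO)/C(=C(/C)C=O)CC[C@]2(C)O)[C@@H]1O | target

Total step count: 19 (13 on the main line, 6 for the dienylboronate 29).
Longest linear sequence: 13 steps (steps 1 to 10 and 17 to 19).

Steps most likely to fail

1. Step 6 (key step). What may go wrong: ionisation at the neopentyl epoxide carbon C-d with a Wagner–Meerwein shift of a ring B bond, methyl instead of ring-bond migration if the substrate reacts through a conformer without antiperiplanar alignment, or activation of the dioxolane by the silyl triflate. Fallback, with a different leaving group and an aluminium alkoxide pinacol-type shift: it sets out from diol 9. OsO4 (5 mol %) with N-methylmorpholine N-oxide should dihydroxylate the ring C alkene anti to the allylic C-a hydroxyl and give the tetraol F1. The less encumbered C-e hydroxyl (the C-d hydroxyl is neopentyl to the spiro carbon) is then mesylated selectively (MsCl, 2,4,6-collidine, CH2Cl2, −20 °C) to the monomesylate F2. Et3Al (CH2Cl2, −78 °C) converts the tertiary carbinol into its aluminium alkoxide and triggers the stereospecific shift of the C-a–C-b bond anti to the mesylate, which should give the dihydroxy methyl ketone F3 with the same configuration at C-e. Bis-silylation (Et3SiOTf, 2,6-lutidine) comes back to the route at 12.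

2. Step 3. What may go wrong: poor facial discrimination at the enone carbonyl, which lies across ring C from the spiro carbon, so that the C-a epimers form in similar amounts; enolisation of the ring B ketone is a lesser concern. Fallback, with the two additions done stepwise in reversed order: it sets out from 8. Luche reduction (NaBH4, CeCl3·7H2O, MeOH, −78 °C) masks the enone carbonyl selectively as the allylic alcohol F4. MeLi/CeCl3 then adds to the ring B ketone to give the diol F5, and MnO2 reoxidises only the allylic alcohol to the hydroxy enone F6. A second MeLi/CeCl3 addition now meets an enone whose C-q branch is tetrahedral and alkoxide-bearing, which changes the conformational bias of ring C and should give the complementary facial outcome at C-a; whichever order favours the C-a hydroxyl syn to C-q is used, and the sequence comes back to the route at 9.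

3. Step 10. What may go wrong: poor control of the alkene geometry in the sigmatropic shift, giving the enal as a mixture in which the formyl group is cis to either ring B neighbour. Fallback, with the geometry fixed by a ring: it sets out from 15. The secondary C-d silyl ether is removed selectively (PPTS, MeOH, 0 °C) to give the keto alcohol F7, which is esterified with 2-(diethoxyphosphoryl)propanoic acid (DCC, DMAP, CH2Cl2) to the phosphonate ester F8. Intramolecular Horner–Wadsworth–Emmons olefination of the C-k ketone (LiCl, DBU, MeCN) closes the seven-membered unsaturated lactone F9, in which the carbonyl carbon is necessarily cis to C-p. iBu2AlH (CH2Cl2, −78 °C) reduces the lactone to the lactol, which is in equilibrium with the hydroxy enal F10, and silylation of the C-d hydroxyl (Et3SiOTf, 2,6-lutidine) traps the open form and comes back to the route at 17.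

Further compounds
F1 | step 6 | tetraol (cis-diol on C-d and C-e anti to the C-a hydroxyl) | C[C@]1(O)CC[C@]2([C@H](CCCO[Si](C)(C)C(C)(C)C)C3(OCCO3)CC[C@]2(C)O)[C@H](O)[C@@H]1O
F2 | step 6 | C-e monomesylate of F1 | C[C@]1(O)CC[C@]2([C@H](CCCO[Si](C)(C)C(C)(C)C)C3(OCCO3)CC[C@]2(C)O)[C@H](O)[C@@H]1OS(C)(=O)=O
F3 | step 6 | dihydroxy methyl ketone (12 without its two triethylsilyl groups) | CC(=O)[C@@H]1CC[C@]2([C@H](CCCO[Si](C)(C)C(C)(C)C)C3(OCCO3)CC[C@]2(C)O)[C@@H]1O
F4 | step 3 | allylic alcohol from 1,2-reduction of the enone of 8 (C-a epimers) | OC1CC[C@]2([C@H](CCCO[Si](C)(C)C(C)(C)C)C3(OCCO3)CCC2=O)C=C1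
F5 | step 3 | diol with secondary allylic alcohol at C-a and methyl carbinol at C-q | OC1CC[C@]2([C@H](CCCO[Si](C)(C)C(C)(C)C)C3(OCCO3)CC[C@]2(C)O)C=C1
F6 | step 3 | hydroxy enone (ring C enone, C-q methyl carbinol) | O=C1CC[C@]2([C@H](CCCO[Si](C)(C)C(C)(C)C)C3(OCCO3)CC[C@]2(C)O)C=C1
F7 | step 10 | keto alcohol (15 with free C-d hydroxyl) | C=C(OS(=O)(=O)C(F)(F)F)[C@@H]1CC[C@]2([C@H](CCCO[Si](C)(C)C(C)(C)C)C(=O)CC[C@]2(C)O[Si](CC)(CC)CC)[C@@H]1O
F8 | step 10 | 2-(diethoxyphosphoryl)propanoate of F7 | C=C(OS(=O)(=O)C(F)(F)F)[C@@H]1CC[C@]2([C@H](CCCO[Si](C)(C)C(C)(C)C)C(=O)CC[C@]2(C)O[Si](CC)(CC)CC)[C@@H]1OC(=O)C(C)P(=O)(OCC)OCC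
F9 | step 10 | seven-membered unsaturated lactone (C-d–O–CO–C(CH3)=C-k) | C=C(OS(=O)(=O)C(F)(F)F)[C@@H]1CC[C@]2([C@H](CCCO[Si](C)(C)C(C)(C)C)C=4CC[C@]2(C)O[Si](CC)(CC)CC)[C@@H]1OC(=O)C(C)=4
F10 | step 10 | hydroxy enal (17 with free C-d hydroxyl) | C=C(OS(=O)(=O)C(F)(F)F)[C@@H]1CC[C@]2([C@H](CCCO[Si](C)(C)C(C)(C)C)/C(=C(/C)C=O)CC[C@]2(C)O[Si](CC)(CC)CC)[C@@H]1O
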